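**Retrosynthetic overview**

1. Target 21 comes from ketone 20 by cleavage of four benzyl ethers. The dodecanoyl group is built on ring D of phenol 16 by ortho-formylation, addition of C11H23MgBr and oxidation; positions 3' and 5' of ring D become equivalent once all three ring D oxygens are free.
2. C2 (S) comes from hydrogenation of the C2=C3 enol ether of 4H-chromene 14 on the face that carries ring D, steered by the ring D carbamate, which is afterwards removed with LiAlH4.
3. Ring C (bonds C3–C4 and O1–C2) and C4 (R) come from a chiral phosphoric acid catalysed annulation of enamide 11 with racemic benzhydrol 7. The feature used: C4 is a diarylmethine carbon on ring A ortho to O1, so ring A with O1 and C4 is a latent ortho-quinone methide (C4 exocyclic, O1 the carbonyl oxygen), and ring D has no free hydroxyl.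
4. Benzhydrol 7 comes from the C4–C1' bond, made by ortho-lithiation of ring D carbamate 2 and addition to ring A aldehyde 4, then deallylation; enamide 11 comes from the oxime of ketone 8.
5. Rings A, B and D are bought as benzene rings; ring C is the only ring formed (step 7).

Key step: step 7

Assumption: the phosphoric acid is taken as the enantiomer that gives the (4R)-chromene; 1, 3 and 8 are taken as catalogue compounds.

**Route**

Step 1
Reactants: 1 3,5-bis(benzyloxy)phenol
Product: 2 3,5-bis(benzyloxy)phenyl N,N-diethylcarbamate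
Conditions: NaH, THF, 0 °C; ClC(O)NEt2, 25 °C
Reagents that add atoms: diethylcarbamoyl chloride, CCN(CC)C(Cl)=O
Why: O-carbamoylation of the sodium phenoxide (nucleophilic acyl substitution) should be clean and installs the group that later directs both the ortho-lithiation and the hydrogenation.

Step 2
Reactants: 3 4-(benzyloxy)-2-hydroxybenzaldehyde
Product: 4 2-(allyloxy)-4-(benzyloxy)benzaldehyde
Conditions: allyl bromide, K2CO3, DMF, 50 °C
Reagents that add atoms: allyl bromide, C=CCBr
Why: Williamson ether synthesis masks the acidic phenol so that the aldehyde stays electrophilic at −78 °C, with a group that cannot migrate to a neighbouring alkoxide and comes off under neutral conditions.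

Step 3
Reactants: 2 3,5-bis(benzyloxy)phenyl N,N-diethylcarbamate; 4 2-(allyloxy)-4-(benzyloxy)benzaldehyde
Product: 6 rac-3,5-bis(benzyloxy)-2-{[2-(allyloxy)-4-(benzyloxy)phenyl](hydroxy)methyl}phenyl N,N-diethylcarbamate, via ortho-lithiated carbamate 5 (not isolated)
Conditions: s-BuLi, TMEDA, THF, −78 °C; then 4, −78 °C; AcOH in THF, −78 °C
Reagents that add atoms: none
Why: Directed ortho-metalation occurs at the position flanked by the carbamate and a benzyloxy group (the two such positions are equivalent), and 1,2-addition of aryllithium 5 to the aldehyde with a cold acidic quench should outrun both the anionic ortho-Fries shift and carbamoyl transfer to the new alkoxide; the carbinol centre forms racemic and is erased in step 7.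

Step 4
Reactants: 6 rac-allyl-protected benzhydrol
Product: 7 rac-3,5-bis(benzyloxy)-2-{[4-(benzyloxy)-2-hydroxyphenyl](hydroxy)methyl}phenyl N,N-diethylcarbamate
Conditions: Pd(PPh3)4 (5 mol%), morpholine, THF, 25 °C; chromatography on Et3N-deactivated silica
Reagents that add atoms: none
Why: Tsuji–Trost deallylation, in which zerovalent palladium ionises the aryl allyl ether to a π-allyl complex that morpholine intercepts, is neutral enough to leave the acid-labile benzhydrol and the carbamate untouched.

Step 5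
Reactants: 8 4'-(benzyloxy)acetophenone
Product: 9 (E)-1-[4-(benzyloxy)phenyl]ethan-1-one oxime
Conditions: NH2OH·HCl, NaOAc, EtOH–H2O, reflux
Reagents that add atoms: hydroxylamine hydrochloride, NO.Cl
Why: Oxime formation by condensation of an aryl methyl ketone with hydroxylamine is routine, and the oxime geometry is of no consequence.

Step 6
Reactants: 9 (E)-1-[4-(benzyloxy)phenyl]ethan-1-one oxime
Product: 11 N-{1-[4-(benzyloxy)phenyl]vinyl}acetamide, via oxime O-acetate 10 (not isolated)
Conditions: Fe powder, Ac2O, AcOH, toluene, 70 °C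
Reagents that add atoms: acetic anhydride, CC(=O)OC(C)=O
Why: Reductive acylation of a ketoxime: O-acetylation, N–O cleavage by zerovalent iron and N-acetylation of the imine, which tautomerises to the terminal enamide.

Step 7
Reactants: 7 rac-ortho-hydroxybenzhydrol; 11 N-{1-[4-(benzyloxy)phenyl]vinyl}acetamide
Product: 14 3,5-bis(benzyloxy)-2-{(4R)-7-(benzyloxy)-2-[4-(benzyloxy)phenyl]-4H-chromen-4-yl}phenyl N,N-diethylcarbamate, via ortho-quinone methide 12 (not isolated), via 2-acetamidochroman 13 (not isolated)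
Conditions: 3,3'-bis(2,4,6-triisopropylphenyl)-1,1'-binaphthyl-2,2'-diyl hydrogen phosphate (10 mol%, enantiomer matched to the required C4 configuration), 11 (1.5 equiv), 3 Å MS, CHCl3, 25 °C then 50 °C, argon
Reagents that add atoms: none
Why: The phosphoric acid ionises the doubly benzylic alcohol 7 with loss of water to ortho-quinone methide 12, in which ring A is the dienone, C4 the exocyclic carbon and O1 the carbonyl oxygen. Hydrogen-bonded to O1 of 12 and to the N–H of 11, the chiral phosphate lets the enamide CH2 carbon add in conjugate fashion to one face of C4 (C3–C4 bond), and this catalyst-controlled facial choice sets the only new stereocentre, C4 (R). The resulting N-acyliminium ion is captured by the ring A phenol oxygen in a 6-exo-trig closure (O1–C2 bond, ring C) to give N,O-acetal 13, which on warming ionises at C2 (stabilised by the 4-benzyloxyphenyl group) and loses acetamide to leave the C2=C3 enol ether. The closest known reaction type is the chiral phosphoric acid catalysed addition of enamides and 1,3-dicarbonyl compounds to ortho-quinone methides generated in situ from ortho-hydroxybenzyl alcohols, a stepwise formal [4+2] annulation to 4H-chromenes. The step needs enantiofacial selectivity at C4, closure onto O1 only, and preference for the enamide over self-condensation: the first rests on the catalyst, the second on ring A holding the only free hydroxyl (the ring D oxygen ortho to C4 is capped as the carbamate), and the third on the excess of enamide and the reduced nucleophilicity of the carbamate-bearing ring D. C2 is left trigonal on purpose, so that its configuration is set only in step 8.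

Step 8
Reactants: 14 (4R)-4H-chromene
Product: 15 3,5-bis(benzyloxy)-2-{(2S,4R)-7-(benzyloxy)-2-[4-(benzyloxy)phenyl]chroman-4-yl}phenyl N,N-diethylcarbamate
Conditions: [Ir(cod)(PCy3)(py)]PF6 (10 mol%), H2 (5 bar), CH2Cl2, 25 °C; 14 used at once, air excluded
Reagents that add atoms: none
Why: Directed homogeneous hydrogenation: the ring D carbamate carbonyl binds the cationic iridium centre and delivers hydrogen to the C2=C3 face on which ring D stands, so that H at C2 ends up cis to ring D and the aryl group trans to it (2S, 2,4-trans), whereas an undirected catalyst would approach the open face and give the cis isomer.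

Step 9
Reactants: 15 (2S,4R)-flavan carbamate
Product: 16 3,5-bis(benzyloxy)-2-{(2S,4R)-7-(benzyloxy)-2-[4-(benzyloxy)phenyl]chroman-4-yl}phenol
Conditions: LiAlH4, THF, 0 °C to reflux; aqueous NaOH work-up
Reagents that add atoms: none
Why: Hydride reduction of the aryl carbamate (attack at the carbonyl, expulsion of the phenoxide, reduction of the formamide to the amine) frees the ring D phenol without touching the benzyl ethers or either stereocentre.

Step 10
Reactants: 16 ring D phenol
Product: 18 4,6-bis(benzyloxy)-3-{(2S,4R)-7-(benzyloxy)-2-[4-(benzyloxy)phenyl]chroman-4-yl}-2-hydroxybenzaldehyde, via salicyl alcohol 17 (not isolated)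
Conditions: MgCl2, Et3N, (CH2O)n, MeCN, reflux; aqueous NH4Cl work-up
Reagents that add atoms: paraformaldehyde (as formaldehyde), C=O
Why: Magnesium-mediated ortho-formylation of phenols (Casnati–Skattebøl reaction), in which the magnesium phenoxide delivers formaldehyde to the ortho carbon and a second formaldehyde oxidises hydroxymethyl intermediate 17 by hydride transfer; ring D holds the only free hydroxyl and its single open ortho position is C3', so only one regioisomer can form.

Step 11
Reactants: 18 ring D salicylaldehyde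
Product: 19 1-(4,6-bis(benzyloxy)-3-{(2S,4R)-7-(benzyloxy)-2-[4-(benzyloxy)phenyl]chroman-4-yl}-2-hydroxyphenyl)dodecan-1-ol (both carbinol epimers)
Conditions: C11H23MgBr (3 equiv), THF, 0 to 25 °C; pH 7 buffer; carried on without chromatography
Reagents that add atoms: undecylmagnesium bromide, CCCCCCCCCCC[Mg]Br
Why: Grignard 1,2-addition to the aldehyde after the first equivalent deprotonates the phenol; the new carbinol centre forms without control and is removed in step 12.

Step 12
Reactants: 19 benzylic carbinol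
Product: 20 1-(4,6-bis(benzyloxy)-3-{(2S,4R)-7-(benzyloxy)-2-[4-(benzyloxy)phenyl]chroman-4-yl}-2-hydroxyphenyl)dodecan-1-one
Conditions: MnO2 (activated, excess), CH2Cl2, 25 °C
Reagents that add atoms: none
Why: Benzylic alcohol oxidation by MnO2 should give the hydrogen-bonded ortho-hydroxyaryl ketone under neutral heterogeneous conditions that spare the flavan and the phenol.

Step 13
Reactants: 20 tetrabenzyl ether of the target
Product: 21 (+)-myristinin A, 1-{2,4,6-trihydroxy-3-[(2S,4R)-7-hydroxy-2-(4-hydroxyphenyl)chroman-4-yl]phenyl}dodecan-1-one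
Conditions: H2 (1 atm), Pd/C (10 wt%), EtOAc–MeOH, 25 °C
Reagents that add atoms: none
Why: Hydrogenolysis of the four aryl benzyl ethers over Pd/C under neutral conditions; the chelated, doubly ortho-oxygenated aryl ketone and the C2–O1 benzylic ether are expected to survive at ambient pressure if the reaction is stopped at full debenzylation.

**Compound list**

1 | 3,5-bis(benzyloxy)phenol | Oc1cc(OCc2ccccc2)cc(OCc2ccccc2)c1 | starting material
2 | 3,5-bis(benzyloxy)phenyl N,N-diethylcarbamate | CCN(CC)C(=O)Oc1cc(OCc2ccccc2)cc(OCc2ccccc2)c1 | intermediate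
3 | 4-(benzyloxy)-2-hydroxybenzaldehyde | O=Cc1ccc(OCc2ccccc2)cc1O | starting material
4 | 2-(allyloxy)-4-(benzyloxy)benzaldehyde | C=CCOc1cc(OCc2ccccc2)ccc1C=O | intermediate
5 | [2,4-bis(benzyloxy)-6-(diethylcarbamoyloxy)phenyl]lithium (transient) | [Li]c1c(OC(=O)N(CC)CC)cc(OCc2ccccc2)cc1OCc1ccccc1 | intermediate
6 | rac-3,5-bis(benzyloxy)-2-{[2-(allyloxy)-4-(benzyloxy)phenyl](hydroxy)methyl}phenyl N,N-diethylcarbamate | CCN(CC)C(=O)Oc1cc(OCc2ccccc2)cc(OCc2ccccc2)c1C(O)c1ccc(OCc2ccccc2)cc1OCC=C | intermediate
7 | rac-3,5-bis(benzyloxy)-2-{[4-(benzyloxy)-2-hydroxyphenyl](hydroxy)methyl}phenyl N,N-diethylcarbamate | CCN(CC)C(=O)Oc1cc(OCc2ccccc2)cc(OCc2ccccc2)c1C(O)c1ccc(OCc2ccccc2)cc1O | intermediate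
8 | 4'-(benzyloxy)acetophenone | CC(=O)c1ccc(OCc2ccccc2)cc1 | starting material
9 | (E)-1-[4-(benzyloxy)phenyl]ethan-1-one oxime | C/C(=N\O)c1ccc(OCc2ccccc2)cc1 | intermediate
10 | (E)-1-[4-(benzyloxy)phenyl]ethan-1-one O-acetyloxime (transient) | C/C(=N\OC(C)=O)c1ccc(OCc2ccccc2)cc1 | intermediate
11 | N-{1-[4-(benzyloxy)phenyl]vinyl}acetamide | C=C(NC(C)=O)c1ccc(OCc2ccccc2)cc1 | intermediate
12 | 3,5-bis(benzyloxy)-2-{[4-(benzyloxy)-6-oxocyclohexa-2,4-dien-1-ylidene]methyl}phenyl N,N-diethylcarbamate (ortho-quinone methide, transient) | O=C1C=C(OCc2ccccc2)C=CC1=Cc1c(OC(=O)N(CC)CC)cc(OCc2ccccc2)cc1OCc1ccccc1 | intermediate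
13 | 2-{(4R)-2-acetamido-7-(benzyloxy)-2-[4-(benzyloxy)phenyl]chroman-4-yl}-3,5-bis(benzyloxy)phenyl N,N-diethylcarbamate (both C2 epimers, transient) | CCN(CC)C(=O)Oc1cc(OCc2ccccc2)cc(OCc2ccccc2)c1[C@@H]1CC(NC(C)=O)(c2ccc(OCc3ccccc3)cc2)Oc2cc(OCc3ccccc3)ccc21 | intermediate
14 | 3,5-bis(benzyloxy)-2-{(4R)-7-(benzyloxy)-2-[4-(benzyloxy)phenyl]-4H-chromen-4-yl}phenyl N,N-diethylcarbamate | CCN(CC)C(=O)Oc1cc(OCc2ccccc2)cc(OCc2ccccc2)c1[C@@H]1C=C(c2ccc(OCc3ccccc3)cc2)Oc2cc(OCc3ccccc3)ccc21 | intermediate
15 | 3,5-bis(benzyloxy)-2-{(2S,4R)-7-(benzyloxy)-2-[4-(benzyloxy)phenyl]chroman-4-yl}phenyl N,N-diethylcarbamate | CCN(CC)C(=O)Oc1cc(OCc2ccccc2)cc(OCc2ccccc2)c1[C@@H]1C[C@@H](c2ccc(OCc3ccccc3)cc2)Oc2cc(OCc3ccccc3)ccc21 | intermediate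
16 | 3,5-bis(benzyloxy)-2-{(2S,4R)-7-(benzyloxy)-2-[4-(benzyloxy)phenyl]chroman-4-yl}phenol | Oc1cc(OCc2ccccc2)cc(OCc2ccccc2)c1[C@@H]1C[C@@H](c2ccc(OCc3ccccc3)cc2)Oc2cc(OCc3ccccc3)ccc21 | intermediate
17 | 3,5-bis(benzyloxy)-2-{(2S,4R)-7-(benzyloxy)-2-[4-(benzyloxy)phenyl]chroman-4-yl}-6-(hydroxymethyl)phenol (transient) | OCc1c(O)c([C@@H]2C[C@@H](c3ccc(OCc4ccccc4)cc3)Oc3cc(OCc4ccccc4)ccc32)c(OCc2ccccc2)cc1OCc1ccccc1 | intermediate
18 | 4,6-bis(benzyloxy)-3-{(2S,4R)-7-(benzyloxy)-2-[4-(benzyloxy)phenyl]chroman-4-yl}-2-hydroxybenzaldehyde | O=Cc1c(O)c([C@@H]2C[C@@H](c3ccc(OCc4ccccc4)cc3)Oc3cc(OCc4ccccc4)ccc32)c(OCc2ccccc2)cc1OCc1ccccc1 | intermediate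
19 | 1-(4,6-bis(benzyloxy)-3-{(2S,4R)-7-(benzyloxy)-2-[4-(benzyloxy)phenyl]chroman-4-yl}-2-hydroxyphenyl)dodecan-1-ol (carbinol epimers) | CCCCCCCCCCCC(O)c1c(O)c([C@@H]2C[C@@H](c3ccc(OCc4ccccc4)cc3)Oc3cc(OCc4ccccc4)ccc32)c(OCc2ccccc2)cc1OCc1ccccc1 | intermediate
20 | 1-(4,6-bis(benzyloxy)-3-{(2S,4R)-7-(benzyloxy)-2-[4-(benzyloxy)phenyl]chroman-4-yl}-2-hydroxyphenyl)dodecan-1-one | CCCCCCCCCCCC(=O)c1c(O)c([C@@H]2C[C@@H](c3ccc(OCc4ccccc4)cc3)Oc3cc(OCc4ccccc4)ccc32)c(OCc2ccccc2)cc1OCc1ccccc1 | intermediate
21 | (+)-myristinin A | CCCCCCCCCCCC(=O)c1c(O)cc(O)c([C@@H]2C[C@@H](c3ccc(O)cc3)Oc3cc(O)ccc32)c1O | target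

**Step count**

Total step count: 13. Longest linear sequence: 10 steps (1 → 2 → 6 → 7 → 14 → 15 → 16 → 18 → 19 → 20 → 21).

**Steps most likely to fail**

Step 7. Ring D must twist out of the quinone methide plane, and its two ortho substituents then lie over both faces of C4. Addition of the enamide may therefore be slow and poorly face-selective, so that the chromene forms with insufficient enantiomeric purity. Fallback, from 7 and 11 back to 14: catalyst control is given up. The two partners are combined under the achiral acid (PhO)2P(O)OH in CHCl3 at 50 °C and pass through 12 and the racemic 2-acetamidochroman F1 to the racemic 4H-chromene F2. This is separated by preparative chromatography on an amylose tris(3,5-dimethylphenylcarbamate) stationary phase. The (4R)-enantiomer is compound 14 and enters step 8; the other enantiomer is discarded.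

Step 8. The carbamate has to reach the iridium centre through an eight-membered chelate. If it does not, hydrogen is delivered to the open face and the 2,4-cis flavan results. An iridium hydride may also move the double bond into C3=C4 and erase C4, or the acidic catalyst may degrade the enol ether. Fallback, from 14 back to 15: C2 is set by reagent control instead. The enol ether of 14 is hydrolysed (aqueous HCl, THF, 25 °C) to the ring-opened ketone 3,5-bis(benzyloxy)-2-{(1R)-1-[4-(benzyloxy)-2-hydroxyphenyl]-3-[4-(benzyloxy)phenyl]-3-oxopropyl}phenyl N,N-diethylcarbamate F3. Corey–Bakshi–Shibata reduction follows, with (S)-1-methyl-3,3-diphenyltetrahydro-1H,3H-pyrrolo[1,2-c][1,3,2]oxazaborole and BH3·SMe2 in THF. It should give the (1R,3R)-carbinol 3,5-bis(benzyloxy)-2-{(1R,3R)-1-[4-(benzyloxy)-2-hydroxyphenyl]-3-[4-(benzyloxy)phenyl]-3-hydroxypropyl}phenyl N,N-diethylcarbamate F4. Mitsunobu etherification (PPh3, diisopropyl azodicarboxylate, THF, 0 °C) then closes ring C through the only free phenol, with inversion at the carbinol carbon, to give the (2S,4R)-flavan 15.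

Step 3. The metalation may go astray: a benzylic OCH2 group may be deprotonated and undergo Wittig rearrangement, or the lithiated carbamate may undergo the anionic ortho-Fries shift before the aldehyde captures it. Fallback, from 1 back to 7 (steps 1–4 are bypassed): the polarity of the C4–C1' bond formation is reversed and no ortho-lithiation is used.
- Phenol 1 is ortho-formylated (MgCl2, Et3N, paraformaldehyde, MeCN, reflux) to 2,4-bis(benzyloxy)-6-hydroxybenzaldehyde F5.
- F5 is carbamoylated (NaH, ClC(O)NEt2, THF) to 3,5-bis(benzyloxy)-2-formylphenyl N,N-diethylcarbamate F6.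
- Purchased 4-bromoresorcinol is monobenzylated at the hydroxyl para to bromine (BnBr, K2CO3, acetone) to 5-(benzyloxy)-2-bromophenol F7; the regioisomer is removed by chromatography.
- F7 is treated with n-BuLi (2.2 equiv, Et2O–THF, −78 to 0 °C) to give lithium 5-(benzyloxy)-2-lithiophenoxide F8.
- F8 is added to F6 at −78 °C and quenched cold with AcOH, which gives benzhydrol 7 directly.

Further compounds
F1 | step 7 | rac-2-{2-acetamido-7-(benzyloxy)-2-[4-(benzyloxy)phenyl]chroman-4-yl}-3,5-bis(benzyloxy)phenyl N,N-diethylcarbamate | CCN(CC)C(=O)Oc1cc(OCc2ccccc2)cc(OCc2ccccc2)c1C1CC(NC(C)=O)(c2ccc(OCc3ccccc3)cc2)Oc2cc(OCc3ccccc3)ccc21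
F2 | step 7 | rac-3,5-bis(benzyloxy)-2-{7-(benzyloxy)-2-[4-(benzyloxy)phenyl]-4H-chromen-4-yl}phenyl N,N-diethylcarbamate | CCN(CC)C(=O)Oc1cc(OCc2ccccc2)cc(OCc2ccccc2)c1C1C=C(c2ccc(OCc3ccccc3)cc2)Oc2cc(OCc3ccccc3)ccc21
F3 | step 8 | 3,5-bis(benzyloxy)-2-{(1R)-1-[4-(benzyloxy)-2-hydroxyphenyl]-3-[4-(benzyloxy)phenyl]-3-oxopropyl}phenyl N,N-diethylcarbamate | CCN(CC)C(=O)Oc1cc(OCc2ccccc2)cc(OCc2ccccc2)c1[C@H](CC(=O)c1ccc(OCc2ccccc2)cc1)c1ccc(OCc2ccccc2)cc1O
F4 | step 8 | 3,5-bis(benzyloxy)-2-{(1R,3R)-1-[4-(benzyloxy)-2-hydroxyphenyl]-3-[4-(benzyloxy)phenyl]-3-hydroxypropyl}phenyl N,N-diethylcarbamate | CCN(CC)C(=O)Oc1cc(OCc2ccccc2)cc(OCc2ccccc2)c1[C@H](C[C@@H](O)c1ccc(OCc2ccccc2)cc1)c1ccc(OCc2ccccc2)cc1O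
F5 | step 3 | 2,4-bis(benzyloxy)-6-hydroxybenzaldehyde | O=Cc1c(O)cc(OCc2ccccc2)cc1OCc1ccccc1
F6 | step 3 | 3,5-bis(benzyloxy)-2-formylphenyl N,N-diethylcarbamate | CCN(CC)C(=O)Oc1cc(OCc2ccccc2)cc(OCc2ccccc2)c1C=O
F7 | step 3 | 5-(benzyloxy)-2-bromophenol | Oc1cc(OCc2ccccc2)ccc1Br
F8 | step 3 | lithium 5-(benzyloxy)-2-lithiophenoxide | [Li]Oc1cc(OCc2ccccc2)ccc1[Li]
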